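**Plan**
1. Cuts (germacrane numbering): the C1 carbinol back to its ketone; the C1–C10 ring bond (alkenyl bromide + aldehyde, Ni/Cr); then the O–C6 and C6–C7 bonds of the butenolide together, giving a (Z)-β-triflyloxy acrylic acid (fragment E: C7–C10, C14, C11–C13) and an alkenyl carbene precursor (fragment W: C1–C6).
2. Enabling feature: C6 is a doubly allylic CH between the C4=C5 alkene and the C7=C11 ring alkene, and the C12 carboxyl oxygen lies cis to it across C7=C11. The five-membered ring O–C12–C11=C7–C6 can therefore be completed by inserting C6 as a one-carbon carbene unit into a C7–Pd bond and capturing the resulting allyl–palladium at C6 with the carboxylate, a [4+1] union.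
3. Forward order: fragment W from neryl acetate; a C11–C13 malonic half-ester; fragment E from methyl (S)-glycidate; the [4+1] union closes the butenolide; Ni/Cr coupling closes the ten-membered ring; oxidation and CBS reduction set C1.
4. Stereochemistry: 4Z from nerol; C8 (S) from the glycidate; C6 (R) induced by C8 in the migratory insertion and kept by inner-sphere C–O formation; C1 (S) by reagent-controlled reduction; the C7=C11 geometry from chelation-controlled (Z)-enol triflation.

Key step: step 15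

Remark: the SMILES is read as 1S,6R,8S with a 4Z (ring-cis) C4=C5 bond, and the route is built for this isomer.

**Step 1**
Reactants: 1 neryl acetate [(2Z)-3,7-dimethylocta-2,6-dien-1-yl acetate]
Product: 2 (2Z)-5-(3,3-dimethyloxiran-2-yl)-3-methylpent-2-en-1-yl acetate (racemic epoxide)
Conditions: mCPBA (1.05 equiv), CH2Cl2, 0 °C
Reagents that add atoms: mCPBA, OOC(=O)c1cccc(Cl)c1
Why: Prilezhaev epoxidation; the remote trisubstituted 6,7-alkene is more electron-rich than the 2,3-alkene carrying the allylic acetate and should react first, and the new racemic centre is cut out in step 2.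

**Step 2**
Reactants: 2 (2Z)-5-(3,3-dimethyloxiran-2-yl)-3-methylpent-2-en-1-yl acetate
Product: 3 (2Z)-3-methyl-6-oxohex-2-en-1-yl acetate
Conditions: H5IO6 (1.1 equiv), THF–H2O, 0 °C
Reagents that add atoms: water, O
Why: periodic acid opens the epoxide to the diol and cleaves it (Malaprade glycol cleavage) in one pot, freeing C1 as the aldehyde and leaving the (Z)-allylic acetate untouched.

**Step 3**
Reactants: 3 (2Z)-3-methyl-6-oxohex-2-en-1-yl acetate
Product: 5 (2Z)-6,6-dimethoxy-3-methylhex-2-en-1-ol, via acetal acetate 4 (not isolated)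
Conditions: HC(OMe)3, MeOH, PPTS (5 mol %), rt; then K2CO3 (0.2 equiv), rt
Reagents that add atoms: trimethyl orthoformate, COC(OC)OC; methanol, CO
Why: acid-catalysed acetalisation masks C1, and carbonate-catalysed transesterification (Zemplén type) in the same pot frees the allylic alcohol without touching the alkene geometry.

**Step 4**
Reactants: 5 (2Z)-6,6-dimethoxy-3-methylhex-2-en-1-ol
Product: 6 (2Z)-6,6-dimethoxy-3-methylhex-2-enal
Conditions: TEMPO (10 mol %), PhI(OAc)2 (1.1 equiv), CH2Cl2, rt
Reagents that add atoms: none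
Why: oxoammonium (TEMPO/PhI(OAc)2) oxidation of the allylic alcohol stops at the enal and is known to convert nerol-type (Z)-allylic alcohols without Z/E scrambling.

**Step 5**
Reactants: 6 (2Z)-6,6-dimethoxy-3-methylhex-2-enal
Product: 7 N'-[(2Z)-6,6-dimethoxy-3-methylhex-2-en-1-ylidene]-4-methylbenzenesulfonohydrazide
Conditions: TsNHNH2 (1.05 equiv), MeOH, 0 °C to rt
Reagents that add atoms: 4-methylbenzenesulfonohydrazide, Cc1ccc(cc1)S(=O)(=O)NN
Why: condensation to the N-tosylhydrazone, the bench-stable precursor of the alkenyl diazo compound used in step 15; the β,β-disubstituted enal disfavours conjugate addition of the hydrazide.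

**Step 6**
Reactants: 8 tert-butyl 3-hydroxypropanoate
Product: 9 tert-butyl 3-[(tert-butyldiphenylsilyl)oxy]propanoate
Conditions: TBDPSCl (1.1 equiv), imidazole (2 equiv), DMF, rt
Reagents that add atoms: tert-butyl(chloro)diphenylsilane, CC(C)(C)[Si](Cl)(c1ccccc1)c1ccccc1
Why: standard silylation; the TBDPS ether is chosen because it survives TFA (step 14) and is not a leaving group towards zerovalent palladium (step 15).

**Step 7**
Reactants: 9 tert-butyl 3-[(tert-butyldiphenylsilyl)oxy]propanoate
Product: 10 3-tert-butoxy-2-{[(tert-butyldiphenylsilyl)oxy]methyl}-3-oxopropanoic acid (racemic)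
Conditions: LiN(iPr)2 (1.1 equiv), THF, −78 °C; CO2 (gas), −78 °C; 1 M HCl
Reagents that add atoms: carbon dioxide, O=C=O
Why: α-carboxylation of the lithium ester enolate gives the malonic half-ester, and generation and quench at −78 °C should outrun β-elimination of silanolate.

**Step 8**
Reactants: 11 methyl (2S)-oxirane-2-carboxylate; 12 (1-bromoethenyl)trimethylsilane
Product: 14 methyl (2S)-2-hydroxy-4-(trimethylsilyl)pent-4-enoate, via alkenyl Grignard reagent 13 (not isolated)
Conditions: Mg, THF, rt; then CuI (10 mol %), 11, THF, −40 °C; aq. NH4Cl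
Reagents that add atoms: none
Why: copper-catalysed Grignard opening of the glycidic ester at its CH2 terminus (SN2) brings in C10 and C14 as a masked 2-bromoallyl unit and leaves the chiral-pool stereocentre (the later C8) untouched.

**Step 9**
Reactants: 14 methyl (2S)-2-hydroxy-4-(trimethylsilyl)pent-4-enoate
Product: 16 methyl (2S)-4-bromo-2-hydroxypent-4-enoate, via dibromide 15 (not isolated)
Conditions: Br2 (1.05 equiv), CH2Cl2, −78 °C; then NaOMe (1.2 equiv), MeOH, 0 °C
Reagents that add atoms: bromine, BrBr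
Why: bromodesilylation of the 1-silylalkene, by anti addition of Br2 and methoxide-induced anti β-elimination of Me3Si/Br, gives the 2-bromoalkene regiospecifically.

**Step 10**
Reactants: 16 methyl (2S)-4-bromo-2-hydroxypent-4-enoate
Product: 17 (2S)-4-bromo-2-hydroxypent-4-enoic acid
Conditions: LiOH (1.5 equiv), THF–H2O, 0 °C; then 1 M HCl
Reagents that add atoms: lithium hydroxide, [Li+].[OH-]
Why: saponification at 0 °C; the α-hydroxy carboxylate does not epimerise and the alkenyl bromide is inert to hydroxide.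

**Step 11**
Reactants: 17 (2S)-4-bromo-2-hydroxypent-4-enoic acid
Product: 18 (2S)-2-acetoxy-4-bromopent-4-enoic acid
Conditions: Ac2O (2.5 equiv), pyridine, DMAP (5 mol %), CH2Cl2, 0 °C to rt; aqueous work-up
Reagents that add atoms: acetic anhydride, CC(=O)OC(C)=O
Why: O-acetylation installs the final C8 acetate, and the mixed anhydride formed at the carboxyl group is hydrolysed on aqueous work-up.

**Step 12**
Reactants: 18 (2S)-2-acetoxy-4-bromopent-4-enoic acid; 10 3-tert-butoxy-2-{[(tert-butyldiphenylsilyl)oxy]methyl}-3-oxopropanoic acid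
Product: 21 tert-butyl (4S)-4-acetoxy-6-bromo-2-{[(tert-butyldiphenylsilyl)oxy]methyl}-3-oxohept-6-enoate (C2 epimers), via acyl imidazolide 19 (not isolated), via magnesium half-ester salt 20 (not isolated)
Conditions: 18, CDI (1.1 equiv), THF, rt; separately 10, Mg(OEt)2 (0.55 equiv), THF, rt; combine, THF, rt to 40 °C; 1 M HCl
Reagents that add atoms: none
Why: Masamune–Brooks decarboxylative Claisen condensation; the neutral magnesium malonate C-acylates with the acyl imidazolide and loses CO2, which avoids strong base and so protects the C8 centre and the β-silyloxy group, while C11 forms as an inconsequential epimer mixture.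

**Step 13**
Reactants: 21 tert-butyl (4S)-4-acetoxy-6-bromo-2-{[(tert-butyldiphenylsilyl)oxy]methyl}-3-oxohept-6-enoate
Product: 22 tert-butyl (2Z,4S)-4-acetoxy-6-bromo-2-{[(tert-butyldiphenylsilyl)oxy]methyl}-3-{[(trifluoromethyl)sulfonyl]oxy}hepta-2,6-dienoate
Conditions: LiOTf (1.5 equiv), Et3N (1.5 equiv), Tf2O (1.2 equiv), CH2Cl2, −78 to 0 °C
Reagents that add atoms: trifluoromethanesulfonic anhydride, O=S(=O)(OS(=O)(=O)C(F)(F)F)C(F)(F)F
Why: O-triflation of the lithium-chelated β-keto ester enolate should give the (Z)-enol triflate with OTf cis to the ester, because the chelate holds the two oxygens syn; this fixes the geometry of the later C7=C11 ring alkene.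

**Step 14**
Reactants: 22 tert-butyl (2Z,4S)-4-acetoxy-6-bromo-2-{[(tert-butyldiphenylsilyl)oxy]methyl}-3-{[(trifluoromethyl)sulfonyl]oxy}hepta-2,6-dienoate
Product: 23 (2Z,4S)-4-acetoxy-6-bromo-2-{[(tert-butyldiphenylsilyl)oxy]methyl}-3-{[(trifluoromethyl)sulfonyl]oxy}hepta-2,6-dienoic acid
Conditions: TFA–CH2Cl2 (1:4), 0 °C to rt
Reagents that add atoms: none
Why: acidolysis of the tert-butyl ester (E1, loss of isobutene) frees the C12 acid, while the primary TBDPS ether, the acetate and the enol triflate are stable to TFA.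

**Step 15**
Reactants: 23 (2Z,4S)-4-acetoxy-6-bromo-2-{[(tert-butyldiphenylsilyl)oxy]methyl}-3-{[(trifluoromethyl)sulfonyl]oxy}hepta-2,6-dienoic acid; 7 N'-[(2Z)-6,6-dimethoxy-3-methylhex-2-en-1-ylidene]-4-methylbenzenesulfonohydrazide
Product: 25 (1S)-3-bromo-1-[(2R)-4-{[(tert-butyldiphenylsilyl)oxy]methyl}-2-[(1Z)-5,5-dimethoxy-2-methylpent-1-en-1-yl]-5-oxo-2,5-dihydrofuran-3-yl]but-3-en-1-yl acetate, via diazoalkene 24 (not isolated)
Conditions: Pd2(dba)3 (2.5 mol %), P(2-furyl)3 (12 mol %), K2CO3 (3 equiv), 1,4-dioxane, 60 °C; 7 (1.0 equiv) added over 6 h to 23 (1.2 equiv)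
Reagents that add atoms: none
Why: Proposed new method: zerovalent palladium inserts into the activated C7–OTf bond of the carboxylate of 23 to give a five-membered oxapalladacycle, diazoalkene 24 (released slowly from 7 by Bamford–Stevens fragmentation) forms an alkenyl carbene on palladium, and migration of the C7 alkenyl group to the carbene carbon makes the C6–C7 bond and an allyl–palladium carboxylate that has no β-hydrogen in its C6-bound form, so that C–O reductive elimination follows. The closest known reaction types are the palladium-catalysed carbene migratory insertion/allyl capture cascades of vinyl halides with diazo compounds or N-tosylhydrazones (carbenylative amination and alkylation, [4+1] annulations) and the Larock annulation of β-halo acids with dienes. The butenolide closes by inner-sphere O–C6 bond formation from the six-membered palladacycle, a 5-exo-type capture of the allyl terminus C6, whereas attack at the tertiary terminus C4 would need a seven-membered ring. C6 is set in the migratory insertion: with H8 eclipsing the C13 methylene (A1,3 strain) the carbene should place its alkenyl group on the face of the small C8 acetoxy group, anti to C9, and retentive C–O reductive elimination then gives 6R. The step needs triflate over alkenyl bromide selectivity (the carboxyl-activated enol triflate should add first), retention of the 4Z alkene (no isomerisation through a C4-bound allyl form), and suppression of pyrazole formation and of acid–diazo esterification (slow addition, carbonate keeps the acid as carboxylate). The slight excess of 23 keeps palladium in its divalent resting state, so that the allylic acetate and the allylic lactone C–O bond of the product are not ionised.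

**Step 16**
Reactants: 25 (1S)-3-bromo-1-[(2R)-4-{[(tert-butyldiphenylsilyl)oxy]methyl}-2-[(1Z)-5,5-dimethoxy-2-methylpent-1-en-1-yl]-5-oxo-2,5-dihydrofuran-3-yl]but-3-en-1-yl acetate
Product: 27 (1S)-3-bromo-1-[(2R)-4-(hydroxymethyl)-2-[(1Z)-2-methyl-5-oxopent-1-en-1-yl]-5-oxo-2,5-dihydrofuran-3-yl]but-3-en-1-yl acetate, via hydroxy acetal 26 (not isolated)
Conditions: HF·pyridine, pyridine, THF, 0 °C to rt; then 1 M aq. HCl, rt
Reagents that add atoms: water, O
Why: fluoride cleaves the silyl ether and dilute aqueous acid then hydrolyses the dimethyl acetal; acetate, butenolide and alkenyl bromide are stable to both.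

**Step 17**
Reactants: 27 (1S)-3-bromo-1-[(2R)-4-(hydroxymethyl)-2-[(1Z)-2-methyl-5-oxopent-1-en-1-yl]-5-oxo-2,5-dihydrofuran-3-yl]but-3-en-1-yl acetate
Product: 28 (1S)-1-[(2R)-4-(acetoxymethyl)-2-[(1Z)-2-methyl-5-oxopent-1-en-1-yl]-5-oxo-2,5-dihydrofuran-3-yl]-3-bromobut-3-en-1-yl acetate
Conditions: Ac2O (1.5 equiv), pyridine, CH2Cl2, 0 °C
Reagents that add atoms: acetic anhydride, CC(=O)OC(C)=O
Why: acetylation of the primary allylic alcohol installs the 13-acetate; the aldehyde is inert under these mild conditions.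

**Step 18**
Reactants: 28 (1S)-1-[(2R)-4-(acetoxymethyl)-2-[(1Z)-2-methyl-5-oxopent-1-en-1-yl]-5-oxo-2,5-dihydrofuran-3-yl]-3-bromobut-3-en-1-yl acetate
Product: 29 (6R,8S)-8,13-diacetoxy-1-hydroxygermacra-4Z,7(11),10(14)-trien-6,12-olide (both C1 epimers)
Conditions: CrCl2 (8 equiv), NiCl2 (2 mol %), DMSO–THF, rt, 2 mM, slow addition of 28; aqueous work-up
Reagents that add atoms: none
Why: Nozaki–Hiyama–Kishi reaction; zerovalent nickel inserts into the C10–Br bond, transmetalation to trivalent chromium and chemoselective 1,2-addition to the C1 aldehyde under high dilution close the ten-membered ring, which the (Z)-C4=C5 alkene and the fused butenolide pre-organise; C1 forms without reliable control and is corrected in steps 19 and 20.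

**Step 19**
Reactants: 29 (6R,8S)-8,13-diacetoxy-1-hydroxygermacra-4Z,7(11),10(14)-trien-6,12-olide (both C1 epimers)
Product: 30 (6R,8S)-8,13-diacetoxy-1-oxogermacra-4Z,7(11),10(14)-trien-6,12-olide
Conditions: Dess–Martin periodinane (1.5 equiv), pyridine (3 equiv), CH2Cl2, 0 °C to rt
Reagents that add atoms: none
Why: Dess–Martin oxidation converges both C1 epimers to the α-methylene ketone under buffered, non-epimerising conditions.

**Step 20**
Reactants: 30 (6R,8S)-8,13-diacetoxy-1-oxogermacra-4Z,7(11),10(14)-trien-6,12-olide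
Product: 31 8α,13-diacetoxy-1α-hydroxygermacra-4,7(11),10(14)-trien-6α,12-olide (1S,6R,8S,4Z; target)
Conditions: (R)-2-methyl-CBS-oxazaborolidine (0.5 equiv), catecholborane (1.5 equiv), toluene, −78 °C; MeOH, then aqueous work-up
Reagents that add atoms: none
Why: Corey–Bakshi–Shibata reduction; with the 2-substituted alkenyl group (C10) as the large and the C2 methylene as the small substituent, the (R)-oxazaborolidine should deliver hydride to give the 1S alcohol, and catecholborane at −78 °C spares the lactone, the acetates and the alkenes.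

**Compound list**
1 | neryl acetate, (2Z)-3,7-dimethylocta-2,6-dien-1-yl acetate | CC(C)=CCC/C(C)=C\COC(C)=O | starting material
2 | (2Z)-5-(3,3-dimethyloxiran-2-yl)-3-methylpent-2-en-1-yl acetate (racemic) | CC1(C)OC1CC/C(C)=C\COC(C)=O | intermediate
3 | (2Z)-3-methyl-6-oxohex-2-en-1-yl acetate | O=CCC/C(C)=C\COC(C)=O | intermediate
4 | (2Z)-6,6-dimethoxy-3-methylhex-2-en-1-yl acetate | COC(OC)CC/C(C)=C\COC(C)=O | intermediate
5 | (2Z)-6,6-dimethoxy-3-methylhex-2-en-1-ol | COC(OC)CC/C(C)=C\CO | intermediate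
6 | (2Z)-6,6-dimethoxy-3-methylhex-2-enal | COC(OC)CC/C(C)=C\C=O | intermediate
7 | N'-[(2Z)-6,6-dimethoxy-3-methylhex-2-en-1-ylidene]-4-methylbenzenesulfonohydrazide | COC(OC)CC/C(C)=C\C=NNS(=O)(=O)c1ccc(C)cc1 | intermediate
8 | tert-butyl 3-hydroxypropanoate | CC(C)(C)OC(=O)CCO | starting material
9 | tert-butyl 3-[(tert-butyldiphenylsilyl)oxy]propanoate | CC(C)(C)OC(=O)CCO[Si](c1ccccc1)(c1ccccc1)C(C)(C)C | intermediate
10 | 3-tert-butoxy-2-{[(tert-butyldiphenylsilyl)oxy]methyl}-3-oxopropanoic acid (racemic) | CC(C)(C)OC(=O)C(CO[Si](c1ccccc1)(c1ccccc1)C(C)(C)C)C(O)=O | intermediate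
11 | methyl (2S)-oxirane-2-carboxylate, methyl (S)-glycidate | COC(=O)[C@@H]1CO1 | starting material
12 | (1-bromoethenyl)trimethylsilane | C=C(Br)[Si](C)(C)C | starting material
13 | [1-(trimethylsilyl)ethenyl]magnesium bromide | C=C([Mg]Br)[Si](C)(C)C | intermediate
14 | methyl (2S)-2-hydroxy-4-(trimethylsilyl)pent-4-enoate | COC(=O)[C@@H](O)CC(=C)[Si](C)(C)C | intermediate
15 | methyl (2S)-4,5-dibromo-2-hydroxy-4-(trimethylsilyl)pentanoate (C4 epimers) | COC(=O)[C@@H](O)CC(Br)(CBr)[Si](C)(C)C | intermediate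
16 | methyl (2S)-4-bromo-2-hydroxypent-4-enoate | COC(=O)[C@@H](O)CC(Br)=C | intermediate
17 | (2S)-4-bromo-2-hydroxypent-4-enoic acid | OC(=O)[C@@H](O)CC(Br)=C | intermediate
18 | (2S)-2-acetoxy-4-bromopent-4-enoic acid | OC(=O)[C@@H](OC(C)=O)CC(Br)=C | intermediate
19 | (2S)-4-bromo-1-(1H-imidazol-1-yl)-1-oxopent-4-en-2-yl acetate | O=C(n1ccnc1)[C@@H](OC(C)=O)CC(Br)=C | intermediate
20 | magnesium bis(3-tert-butoxy-2-{[(tert-butyldiphenylsilyl)oxy]methyl}-3-oxopropanoate) | [Mg+2].CC(C)(C)OC(=O)C(CO[Si](c1ccccc1)(c1ccccc1)C(C)(C)C)C([O-])=O.CC(C)(C)OC(=O)C(CO[Si](c1ccccc1)(c1ccccc1)C(C)(C)C)C([O-])=O | intermediate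
21 | tert-butyl (4S)-4-acetoxy-6-bromo-2-{[(tert-butyldiphenylsilyl)oxy]methyl}-3-oxohept-6-enoate (C2 epimers) | CC(C)(C)OC(=O)C(CO[Si](c1ccccc1)(c1ccccc1)C(C)(C)C)C(=O)[C@@H](OC(C)=O)CC(Br)=C | intermediate
22 | tert-butyl (2Z,4S)-4-acetoxy-6-bromo-2-{[(tert-butyldiphenylsilyl)oxy]methyl}-3-{[(trifluoromethyl)sulfonyl]oxy}hepta-2,6-dienoate | CC(C)(C)OC(=O)/C(CO[Si](c1ccccc1)(c1ccccc1)C(C)(C)C)=C(\OS(=O)(=O)C(F)(F)F)[C@@H](OC(C)=O)CC(Br)=C | intermediate
23 | (2Z,4S)-4-acetoxy-6-bromo-2-{[(tert-butyldiphenylsilyl)oxy]methyl}-3-{[(trifluoromethyl)sulfonyl]oxy}hepta-2,6-dienoic acid | OC(=O)/C(CO[Si](c1ccccc1)(c1ccccc1)C(C)(C)C)=C(\OS(=O)(=O)C(F)(F)F)[C@@H](OC(C)=O)CC(Br)=C | intermediate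
24 | (2Z)-1-diazo-6,6-dimethoxy-3-methylhex-2-ene | COC(OC)CC/C(C)=C\C=[N+]=[N-] | intermediate
25 | (1S)-3-bromo-1-[(2R)-4-{[(tert-butyldiphenylsilyl)oxy]methyl}-2-[(1Z)-5,5-dimethoxy-2-methylpent-1-en-1-yl]-5-oxo-2,5-dihydrofuran-3-yl]but-3-en-1-yl acetate | COC(OC)CC/C(C)=C\[C@H]1OC(=O)C(CO[Si](c2ccccc2)(c2ccccc2)C(C)(C)C)=C1[C@@H](OC(C)=O)CC(Br)=C | intermediate
26 | (1S)-3-bromo-1-[(2R)-2-[(1Z)-5,5-dimethoxy-2-methylpent-1-en-1-yl]-4-(hydroxymethyl)-5-oxo-2,5-dihydrofuran-3-yl]but-3-en-1-yl acetate | COC(OC)CC/C(C)=C\[C@H]1OC(=O)C(CO)=C1[C@@H](OC(C)=O)CC(Br)=C | intermediate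
27 | (1S)-3-bromo-1-[(2R)-4-(hydroxymethyl)-2-[(1Z)-2-methyl-5-oxopent-1-en-1-yl]-5-oxo-2,5-dihydrofuran-3-yl]but-3-en-1-yl acetate | O=CCC/C(C)=C\[C@H]1OC(=O)C(CO)=C1[C@@H](OC(C)=O)CC(Br)=C | intermediate
28 | (1S)-1-[(2R)-4-(acetoxymethyl)-2-[(1Z)-2-methyl-5-oxopent-1-en-1-yl]-5-oxo-2,5-dihydrofuran-3-yl]-3-bromobut-3-en-1-yl acetate | O=CCC/C(C)=C\[C@H]1OC(=O)C(COC(C)=O)=C1[C@@H](OC(C)=O)CC(Br)=C | intermediate
29 | (6R,8S)-8,13-diacetoxy-1-hydroxygermacra-4Z,7(11),10(14)-trien-6,12-olide (both C1 epimers) | C=C1C[C@H](OC(C)=O)C2=C(COC(C)=O)C(=O)O[C@@H]2/C=C(/C)CCC1O | intermediate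
30 | (6R,8S)-8,13-diacetoxy-1-oxogermacra-4Z,7(11),10(14)-trien-6,12-olide | C=C1C[C@H](OC(C)=O)C2=C(COC(C)=O)C(=O)O[C@@H]2/C=C(/C)CCC1=O | intermediate
31 | 8α,13-diacetoxy-1α-hydroxygermacra-4,7(11),10(14)-trien-6α,12-olide (1S,6R,8S,4Z) | C=C1C[C@H](OC(C)=O)C2=C(COC(C)=O)C(=O)O[C@@H]2/C=C(/C)CC[C@@H]1O | target

**Step count**
Total: 20 steps. Longest linear sequence: 13 steps (steps 8 to 20, from methyl (S)-glycidate 11). Steps 1 to 5 (fragment W) and 6 to 7 (half-ester) are side branches.

**Steps most likely to fail, with fallbacks**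

Step 15 (proposed new method). The alkenyl diazo compound 24 may be lost to pyrazole by electrocyclisation before palladium captures it. The allyl–palladium intermediate may isomerise through its C4-bound form, with loss of the 4Z geometry or β-hydride loss. Face selection at C6 in the migratory insertion may be weak, and the carbonate may slowly epimerise C6 of the product through γ-deprotonation. The fallback uses known chemistry and sets out from acid 23 (as its sodium salt) and aldehyde 6. A Ni/Cr-mediated Nozaki–Hiyama–Kishi coupling of the enol triflate with the aldehyde (CrCl2, NiCl2 cat., DMSO, chiral sulfonamide ligand on chromium) should give (2E,4S)-4-acetoxy-6-bromo-2-{[(tert-butyldiphenylsilyl)oxy]methyl}-3-[(1R,2Z)-1-hydroxy-6,6-dimethoxy-3-methylhex-2-en-1-yl]hepta-2,6-dienoic acid F1. This (cis) γ-hydroxy acid should close on mildly acidic work-up (citric acid) to butenolide 25, where the route is rejoined. In this fallback the C6–C7 bond comes from the alkenylchromium addition, C6 rests on the chromium ligand (the epimers are separable), and the lactone closes by acyl substitution.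

Step 18. The zerovalent nickel co-catalyst may ionise the primary allylic acetate next to the lactone (an activated 2-(acetoxymethyl)alk-2-enoate). Allylchromium species would then add to the aldehyde or be reduced, in competition with the slow closure of the ten-membered ring. The fallback changes the order of events so that ring closure precedes the installation of the 13-acetate; it sets out from 25 and comes back at 30. Selective acetal hydrolysis (PPTS, acetone–H2O) gives (1S)-3-bromo-1-[(2R)-4-{[(tert-butyldiphenylsilyl)oxy]methyl}-2-[(1Z)-2-methyl-5-oxopent-1-en-1-yl]-5-oxo-2,5-dihydrofuran-3-yl]but-3-en-1-yl acetate F2. Ni/Cr ring closure of this silyl ether, which carries no primary allylic ester, gives (6R,8S)-8-acetoxy-13-[(tert-butyldiphenylsilyl)oxy]-1-hydroxygermacra-4Z,7(11),10(14)-trien-6,12-olide F3. Dess–Martin oxidation gives the 1-oxo compound (6R,8S)-8-acetoxy-13-[(tert-butyldiphenylsilyl)oxy]-1-oxogermacra-4Z,7(11),10(14)-trien-6,12-olide F4. HF·pyridine then frees (6R,8S)-8-acetoxy-13-hydroxy-1-oxogermacra-4Z,7(11),10(14)-trien-6,12-olide F5, and Ac2O/pyridine converts it to enone 30.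

Step 20. The conformational bias of the ten-membered enone may override the catalyst (mismatched case), so that hydride arrives from the wrong face, or conjugate reduction of the exo-methylene ketone may compete. The fallback replaces reagent control by substrate control plus inversion; it sets out from 30 and comes back at 31. Luche reduction (NaBH4, CeCl3, MeOH, −78 °C), which follows the ring bias, should give the 1R epimer (1R,6R,8S)-8,13-diacetoxy-1-hydroxygermacra-4Z,7(11),10(14)-trien-6,12-olide F6. Mitsunobu inversion with chloroacetic acid (PPh3, DIAD, toluene, 0 °C) gives the 1S chloroacetate (1S,6R,8S)-8,13-diacetoxy-1-(chloroacetoxy)germacra-4Z,7(11),10(14)-trien-6,12-olide F7. Thiourea with NaHCO3 in ethanol cleaves the chloroacetate in the presence of the two acetates to give 31.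

**Further compounds**
F1 | step 15 | (2E,4S)-4-acetoxy-6-bromo-2-{[(tert-butyldiphenylsilyl)oxy]methyl}-3-[(1R,2Z)-1-hydroxy-6,6-dimethoxy-3-methylhex-2-en-1-yl]hepta-2,6-dienoic acid | OC(=O)/C(CO[Si](c1ccccc1)(c1ccccc1)C(C)(C)C)=C(\[C@H](O)/C=C(/C)CCC(OC)OC)[C@@H](OC(C)=O)CC(Br)=C
F2 | step 18 | (1S)-3-bromo-1-[(2R)-4-{[(tert-butyldiphenylsilyl)oxy]methyl}-2-[(1Z)-2-methyl-5-oxopent-1-en-1-yl]-5-oxo-2,5-dihydrofuran-3-yl]but-3-en-1-yl acetate | O=CCC/C(C)=C\[C@H]1OC(=O)C(CO[Si](c2ccccc2)(c2ccccc2)C(C)(C)C)=C1[C@@H](OC(C)=O)CC(Br)=C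
F3 | step 18 | (6R,8S)-8-acetoxy-13-[(tert-butyldiphenylsilyl)oxy]-1-hydroxygermacra-4Z,7(11),10(14)-trien-6,12-olide (both C1 epimers) | C=C1C[C@H](OC(C)=O)C2=C(CO[Si](c3ccccc3)(c3ccccc3)C(C)(C)C)C(=O)O[C@@H]2/C=C(/C)CCC1O
F4 | step 18 | (6R,8S)-8-acetoxy-13-[(tert-butyldiphenylsilyl)oxy]-1-oxogermacra-4Z,7(11),10(14)-trien-6,12-olide | C=C1C[C@H](OC(C)=O)C2=C(CO[Si](c3ccccc3)(c3ccccc3)C(C)(C)C)C(=O)O[C@@H]2/C=C(/C)CCC1=O
F5 | step 18 | (6R,8S)-8-acetoxy-13-hydroxy-1-oxogermacra-4Z,7(11),10(14)-trien-6,12-olide | C=C1C[C@H](OC(C)=O)C2=C(CO)C(=O)O[C@@H]2/C=C(/C)CCC1=O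
F6 | step 20 | (1R,6R,8S)-8,13-diacetoxy-1-hydroxygermacra-4Z,7(11),10(14)-trien-6,12-olide | C=C1C[C@H](OC(C)=O)C2=C(COC(C)=O)C(=O)O[C@@H]2/C=C(/C)CC[C@H]1O
F7 | step 20 | (1S,6R,8S)-8,13-diacetoxy-1-(chloroacetoxy)germacra-4Z,7(11),10(14)-trien-6,12-olide | C=C1C[C@H](OC(C)=O)C2=C(COC(C)=O)C(=O)O[C@@H]2/C=C(/C)CC[C@@H]1OC(=O)CCl
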